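Assumption: the target has no stereocentre (it is achiral), so there is no configuration to set or protect.

**Retrosynthetic overview**
- Target 7 ⇐ benzylic C–S bond: methanesulfinate 5 captures the para-quinone methide/benzylic cation of lanosol 6, which comes from aldehyde 4 by reduction in the same flask.
- 4 ⇐ C–Br bond: bromination of catechol aldehyde 3 at C2, para to the C5 hydroxyl.
- 3 ⇐ aryl C–O bond (key step): mono-hydroxylation of one of the two equivalent C–Br bonds of 3,5-dibromo-4-hydroxybenzaldehyde 1.
- No ring is built: the benzene ring is bought with 1. The five-membered borate ring of 2 is formed and cleaved within step 1.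

**Route**

Step 1
Reactants: 1 3,5-dibromo-4-hydroxybenzaldehyde
Product: 3 3-bromo-4,5-dihydroxybenzaldehyde, via cyclic catechol borate 2 (not isolated)
Conditions: Cu2O (5 mol %), B(OH)3 (4 equiv), KOH (4.5 equiv; borate buffer, pH ≈ 10), degassed H2O–DMSO 4:1, 115 °C, N2, 16 h; then 2 M HCl, rt
Reagents that add atoms: potassium hydroxide, [K+].[OH-] (O of the new hydroxyl); boric acid, OB(O)O (B–OH of 2 only, released again on work-up)
Why: Proposed new method: borate-gated, ligand-free Cu(I) mono-hydroxylation, in which the phenoxide of 1 binds Cu(I) and directs oxidative addition into an ortho C–Br bond, hydroxide (or borate) on copper forms the C5–O bond by reductive elimination, and the new catecholate is trapped at once by the buffer as cyclic borate 2, which has no free ortho-phenoxide to steer copper to the second C–Br and cannot chelate copper or be air-oxidised, so the exchange stops after one bromide; the closest known reaction type is the Cu-mediated Ullmann hydroxylation of ortho-halophenols in aqueous alkali (5-bromovanillin or 5-iodovanillin to 5-hydroxyvanillin), which has no such control over a second halide.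

Step 2
Reactants: 3 3-bromo-4,5-dihydroxybenzaldehyde
Product: 4 2,3-dibromo-4,5-dihydroxybenzaldehyde
Conditions: Br2 (1.1 equiv), Fe powder (5 mol %), AcOH, rt → 45 °C
Reagents that add atoms: bromine, BrBr
Why: Electrophilic aromatic bromination in which the C5 hydroxyl directs para to C2 (the C4 hydroxyl has no free ortho or para site and the aldehyde deactivates C2 and C6 equally), the same site preference as in the bromination of 5-bromovanillin to 5,6-dibromovanillin, while the aldehyde and bromine make the catechol electron-poor enough to resist oxidation by Br2.

Step 3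
Reactants: 4 2,3-dibromo-4,5-dihydroxybenzaldehyde; 5 sodium methanesulfinate
Product: 7 3,4-dibromo-5-[(methylsulfonyl)methyl]benzene-1,2-diol, via lanosol 6 (not isolated)
Conditions: NaBH4 (1.5 equiv), THF–H2O, 0 °C; then 5 (3 equiv), 2 M aq. HCl to pH 2, 50 °C
Reagents that add atoms: none
Why: Borohydride reduction of the aldehyde gives the para-hydroxybenzylic alcohol 6, which ionises under acid to a para-quinone methide/benzylic cation that the soft sulfinate captures at sulfur (1,6-conjugate addition, irreversible S-alkylation), giving the sulfone directly.

**Compound list**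
1 | 3,5-dibromo-4-hydroxybenzaldehyde | O=Cc1cc(Br)c(O)c(Br)c1 | starting material
2 | 7-bromo-2-hydroxy-1,3,2-benzodioxaborole-5-carbaldehyde (cyclic borate of 3, present in the buffer as its hydroxyborate anion) | O=Cc1cc(Br)c2OB(O)Oc2c1 | intermediate
3 | 3-bromo-4,5-dihydroxybenzaldehyde | O=Cc1cc(O)c(O)c(Br)c1 | intermediate
4 | 2,3-dibromo-4,5-dihydroxybenzaldehyde | O=Cc1cc(O)c(O)c(Br)c1Br | intermediate
5 | sodium methanesulfinate | CS(=O)[O-].[Na+] | starting material
6 | 3,4-dibromo-5-(hydroxymethyl)benzene-1,2-diol (lanosol) | OCc1cc(O)c(O)c(Br)c1Br | intermediate
7 | 3,4-dibromo-5-[(methylsulfonyl)methyl]benzene-1,2-diol | CS(=O)(=O)Cc1cc(O)c(O)c(Br)c1Br | target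

**Totals**
Total step count: 3. Longest linear sequence: 3 (1 → 3 → 4 → 7).

**Steps most likely to fail**

1. Step 1 (the proposed new mono-hydroxylation). The risks are over-hydroxylation to 3,4,5-trihydroxybenzaldehyde if the borate trap is not fast or tight enough, slow turnover at the low hydroxide concentration of a pH 10 buffer, and reductive loss of bromine. The fallback uses known chemistry, sets out from 1 and comes back at 3. Copper-catalysed Ullmann methoxylation of 1 (NaOMe 2.2 equiv, CuCl 10 mol %, DMF–MeOH, 100 °C), the reaction type used to make syringaldehyde from this dibromide, is stopped after the first exchange to give 3-bromo-4-hydroxy-5-methoxybenzaldehyde F1. The methyl ether is then cleaved with BBr3 (CH2Cl2, −78 °C → rt, aqueous work-up) to give 3.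

2. Step 2 (bromination of the free catechol). The risks are partial attack at C6 (ortho to the C5 hydroxyl) and oxidation of the catechol to an ortho-quinone by Br2. The fallback sets out from 3 and comes back at 4, and masks the catechol before bromination. Treating 3 with CH2Br2 and Cs2CO3 (DMF, 90 °C) gives 7-bromo-1,3-benzodioxole-5-carbaldehyde F2. Bromination (Br2, Fe cat., AcOH), which goes para to the ring oxygen as with piperonal, gives 6,7-dibromo-1,3-benzodioxole-5-carbaldehyde F3. The methylene acetal is then cleaved with BBr3 (CH2Cl2, then water) to give 4.

3. Step 3 (one-pot reduction and sulfinate capture). The risks are self-condensation of lanosol through its quinone methide (dibenzyl ether or diarylmethane formation), O-alkylation of the sulfinate, and decomposition of methanesulfinic acid in acid. The fallback sets out from 4 and comes back at 7, and avoids the free benzylic alcohol. Condensing 4 with methanesulfonohydrazide (MeOH, rt) gives N'-[(E)-(2,3-dibromo-4,5-dihydroxyphenyl)methylidene]methanesulfonohydrazide F4. Base-mediated nitrogen loss from this sulfonylhydrazone (K2CO3, cat. CuBr, dioxane, 100 °C, N2) recombines the released methanesulfinate at the benzylic carbon and gives 7.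

**Further compounds**
F1 | step 1 | 3-bromo-4-hydroxy-5-methoxybenzaldehyde (5-bromovanillin) | COc1cc(C=O)cc(Br)c1O
F2 | step 2 | 7-bromo-1,3-benzodioxole-5-carbaldehyde | O=Cc1cc(Br)c2OCOc2c1
F3 | step 2 | 6,7-dibromo-1,3-benzodioxole-5-carbaldehyde | O=Cc1cc2OCOc2c(Br)c1Br
F4 | step 3 | N'-[(E)-(2,3-dibromo-4,5-dihydroxyphenyl)methylidene]methanesulfonohydrazide | CS(=O)(=O)N/N=C/c1cc(O)c(O)c(Br)c1Br
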